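The ochre run, charged at 0.025 M, showed target at 27.6 % after 1.00 h, but by 6.00 h substrate and target moved no more than the scatter of 0.5 percentage points allows. The grey run, with a larger charge of 0.038 M, stood at the same level, so I read both late stretches as rest, which is thermodynamic control.

| setting | ochre | grey | flask |
|---|---|---|---|
| substrate | 0.025 M | 0.038 M | 0.050 M |
| remark | run made earlier | run made earlier |  |
| time |  |  | 25 h |

| run | time / h | substrate / % | target / % |
|---|---|---|---|
| ochre | 1.00 | 14.2 | 27.6 |
| ochre | 3.00 | 12.4 | 23.3 |
| ochre | 6.00 | 11.4 | 22.0 |
| ochre | 8.00 | 12.3 | 22.7 |
| ochre | 12.0 | 11.3 | 21.6 |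
| ochre | 15.0 | 12.0 | 22.4 |
| ochre | 20.0 | 11.8 | 23.2 |
| grey | 3.00 | 12.2 | 23.8 |
| grey | 6.00 | 11.5 | 22.5 |
| grey | 8.00 | 11.6 | 21.6 |
| grey | 12.0 | 10.8 | 23.5 |
| grey | 15.0 | 11.9 | 22.1 |
| grey | 20.0 | 12.9 | 22.3 |

(standard deviation of a reading: 0.5 percentage points)

- steps that have been proposed: substrate <-> target; substrate <-> isomer of the product; substrate <-> dormant form
- what has gone from substrate into another species counts as reacted, even if it can come back
- the reaction counts as stopped when no species that holds the substrate changes by six tenths of a point or more over the second half of the time

- which holds at 25 h: what has brought the reaction to rest, or that it has not come to rest (forward and back rates have come level / it is still moving / all of the substrate has reacted)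
- conversion of substrate at 25 h
- amount of target at 25 h, in percent of the substrate charged

Each proposed step turns one molecule into one, so the charge cancels from any ratio of fractions at rest. From the readings at 15.0 h and 20.0 h in both runs, I took a mean substrate fraction of 12.1 % and a mean target fraction of 22.5 %. Their quotient is the rest ratio, target over substrate once forward and back rates are level: 1.85.

I read both runs as level from 6.00 h, a quarter of the time asked for the flask at 0.050 M. So my own reckoning for that flask was conversion 87.9 % and target 22.5 %.

The forecast, from a wider stretch of readings, said forward and back rates have come level, with conversion 88.2 % (87.4 % to 89 %) and target 22.4 % (21.6 % to 23.2 %), holding that “the position of rest does not depend on concentration”.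

The flask gave forward and back rates have come level, conversion 88.3 % and target 22.2 %.

    substrate ⇌ target (K = 1.90, k = 0.00122 s⁻¹)
    substrate ⇌ isomer of the product (K = 3.14, k = 4.48 × 10⁻⁴ s⁻¹)
    substrate ⇌ dormant form (K = 2.50, k = 0.00232 s⁻¹)

So the flask at 25 h stood at rest, with target over substrate at 1.90, beside the 1.85 read from the earlier runs. Left ten times as long, the flask still showed conversion 88.3 %. The neighbouring flask, the same charge read at 15 h, kept 12 % as substrate, and the rest ratio turns that into 21.7 % of target. That neighbour held 22.2 %.

All runs are calculated on assumed constants, and the scatter is random.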